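## Retrosynthetic overview

- **Feature.** Ring A carries three adjacent oxygens (C1–OMe, C2–OH, C3–OAr) and bromine on all remaining carbons (C4, C5, C6). C2 is the carbon that becomes carbanionic when an O-nucleophile adds to 3-methoxybenzyne. C4–C6 can be filled last without any regiocontrol.
- **Disconnection 1** (last step forward): the three C–Br bonds of ring A are removed together, leading back to 2-(2,4-dibromophenoxy)-6-methoxyphenol. Ring B (C1′–O, Br at C2′ and C4′) keeps the bromines of the purchased phenol.
- **Disconnection 2:** C2–OH goes back to C2–B, by oxidation of an aryl borate.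
- **Disconnection 3** (key): C3–O(aryl) and C2–B are cut together, leading back to 3-methoxybenzyne, 2,4-dibromophenoxide and triisopropyl borate.
- **Rings.** No ring is built. Both benzene rings are bought intact and joined through the ether oxygen in the key step.

Key step: step 2

Remark: the target has no stereocentre and its diaryl ether axes rotate freely, so it is one achiral compound and there is nothing to set or preserve.

## Route

**Step 1**
Reactants: 1 2,4-dibromophenol
Product: 2 cesium 2,4-dibromophenoxide
Conditions: CsOH·H2O (titrated, 1.00 equiv), MeOH, rt; evaporate; PhMe azeotrope (×3); 80 °C, high vacuum; store under Ar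
Reagents that add atoms: cesium hydroxide monohydrate, O.[OH-].[Cs+]
Why: A simple acid–base reaction of an acidic phenol (pKa near 8) with hydroxide should go to completion, and exact stoichiometry with azeotropic drying should leave neither free phenol nor water as a proton source for step 2.

**Step 2**
Reactants: 2 cesium 2,4-dibromophenoxide (1.5 equiv); 3 3-methoxy-2-(trimethylsilyl)phenyl trifluoromethanesulfonate (1.0 equiv); 4 triisopropyl borate (6 equiv)
Product: 6 cesium [2-(2,4-dibromophenoxy)-6-methoxyphenyl]triisopropoxyborate, via 3-methoxybenzyne 5 (not isolated)
Conditions: 2, 4, CsF (flame-dried, 3 equiv), 18-crown-6 (dried, 1.5 equiv), 4 Å MS, THF, 35 °C, Ar; 3 in THF by syringe pump over 6 h; then concentrate in vacuo (removes THF, Me3SiF and excess 4); the crude solid is taken on unpurified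
Reagents that add atoms: triisopropyl borate (4), CC(C)OB(OC(C)C)OC(C)C
Why: Proposed new method: fluoride attacks the SiMe3 group of 3 and triflate departs to give 3-methoxybenzyne 5, whose triple bond is distorted by the σ-withdrawing OMe so that the terminus meta to OMe is the more electrophilic carbon; phenoxide 2 adds there (C3–O bond) and the charge develops at C2, in the ring plane between the two C–O dipoles that stabilise it. This aryl anion is then caught at the vacant boron orbital of 4, which is present in large excess and loosely associated with the cesium phenoxide ion pair, to give the tetracoordinate borate 6 (C2–B bond), a net oxy-borylation across the former triple bond. The closest known reaction types are the fluoride-induced O-arylation of phenols with silylaryl triflates, three-component aryne couplings in which the aryl anion is taken by CO2, carbonyl compounds or halogen donors, and the fluoride-triggered transfer of a carbanion from silicon to a trialkyl borate (Me3SiCF3, KF and B(OMe)3 giving the trifluoromethylborate salt), which shows that fluoride still reaches silicon beside a borate ester; what is new is a borate ester as third component of an aryne coupling. No ring is closed and no stereocentre is formed. Regioselectivity of the addition is secured by the methoxy-induced aryne distortion, reinforced by steric shielding of the carbon next to OMe. Boron over proton capture is secured by a medium free of O–H, N–H and acidic C–H bonds (no MeCN, no ammonium fluoride, dried salts, sieves), by slow addition of 3 so that aryne and triflate stay dilute, and by the excess of 4; ortho-lithiation, the usual entry to this carbanion, is excluded by the two C–Br bonds and the acidic C3′–H of ring B.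

**Step 3**
Reactants: 6 cesium [2-(2,4-dibromophenoxy)-6-methoxyphenyl]triisopropoxyborate (crude)
Product: 7 2-(2,4-dibromophenoxy)-6-methoxyphenol
Conditions: THF, 0 °C; 30% aq H2O2 (5 equiv) first, then 2 M NaOH (3 equiv), 0 °C to rt, 1 h; aq Na2S2O3; 1 M HCl to pH 4; extraction into dilute NaOH and re-acidification, then chromatography (removes neutral material and recovered 1)
Reagents that add atoms: hydrogen peroxide, OO
Why: This is a standard oxidative C–B cleavage (hydroperoxide binds boron, the aryl group shifts 1,2 from B to O, and the borate ester hydrolyses), which leaves aryl bromides and ethers untouched and, with peroxide added first in the cold, should outrun protodeboronation of the doubly ortho-oxygenated aryl boron species.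

**Step 4**
Reactants: 7 2-(2,4-dibromophenoxy)-6-methoxyphenol; 8 bromine (3.2 equiv)
Product: 9 3,4,5-tribromo-2-(2,4-dibromophenoxy)-6-methoxyphenol (target CNP0152859.0)
Conditions: Br2 added in portions, AcOH/CH2Cl2 1:1 (anhydrous), 0 °C to rt, then 40 °C until the dibromide is consumed (HPLC control); aq NaHSO3
Reagents that add atoms: bromine (8), BrBr
Why: This is an exhaustive electrophilic aromatic bromination in which C4 and C6 are each ortho/para to both ether oxygens and C5 is para to the free OH, so all three C–H sites of ring A are strongly activated, whereas the only activated open site of ring B (C6′) is meta to two bromines; the medium is left unbuffered because acetate with bromine drives para-bromophenols to 4,4-dibromocyclohexadienones, and the bisulfite quench returns any such dienone to the phenol.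

## Compound list

1 | 2,4-dibromophenol | Oc1ccc(Br)cc1Br | starting material
2 | cesium 2,4-dibromophenoxide | [Cs+].[O-]c1ccc(Br)cc1Br | intermediate
3 | 3-methoxy-2-(trimethylsilyl)phenyl trifluoromethanesulfonate | COc1cccc(OS(=O)(=O)C(F)(F)F)c1[Si](C)(C)C | starting material
4 | triisopropyl borate | CC(C)OB(OC(C)C)OC(C)C | starting material
5 | 3-methoxybenzyne (1,2-didehydro-3-methoxybenzene) | COC1=CC=CC#C1 | intermediate
6 | cesium [2-(2,4-dibromophenoxy)-6-methoxyphenyl]triisopropoxyborate | [Cs+].COc1cccc(Oc2ccc(Br)cc2Br)c1[B-](OC(C)C)(OC(C)C)OC(C)C | intermediate
7 | 2-(2,4-dibromophenoxy)-6-methoxyphenol | COc1cccc(Oc2ccc(Br)cc2Br)c1O | intermediate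
8 | bromine | BrBr | starting material
9 | 3,4,5-tribromo-2-(2,4-dibromophenoxy)-6-methoxyphenol | COc1c(O)c(Oc2ccc(Br)cc2Br)c(Br)c(Br)c1Br | target

Total step count: 4
Longest linear sequence: 4 steps (1 → 2 → 6 → 7 → 9)

## Steps most likely to fail

**Step 2 (Proposed new method).**

- What may go wrong:
  - The aryl anion may be quenched by trace or solvent-derived protons before boron reaches it.
  - The anion may abstract bromine or the C3′ proton from a ring-B unit.
  - Fluoride may be held back by the borate so that aryne release stalls.
  - Isopropoxide shed from ate complexes may compete with the phenoxide as nucleophile.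
- Fallback (known chemistry, no aryne), setting out from 2 and returning at 7:
  - 2 is heated with purchased 2-fluoro-6-methoxybenzaldehyde (COc1cccc(F)c1C=O) in DMAc at 120–140 °C. This nucleophilic aromatic substitution ortho to the formyl group should give 2-(2,4-dibromophenoxy)-6-methoxybenzaldehyde F1.
  - Baeyer–Villiger (Dakin-type) oxidation of this electron-rich aldehyde with mCPBA in CH2Cl2 should give 2-(2,4-dibromophenoxy)-6-methoxyphenyl formate F2.
  - K2CO3 in MeOH cleaves F2 to 7.

**Step 4.**

- What may go wrong:
  - The bromination may stall at the dibromide stage.
  - The free phenol may be oxidised through ipso-bromination to dienone or quinone material.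
  - Bromine may spill over to C6′ of ring B when the last substitution is forced.
- Fallback (staged, protected bromination), setting out from 7 and returning at 9:
  - Ac2O/pyridine/DMAP converts 7 into 2-(2,4-dibromophenoxy)-6-methoxyphenyl acetate F3, in which the oxidation-prone OH is masked and only the two positions ortho/para to both ethers remain activated.
  - Br2 (2.1 equiv) in AcOH at rt to 50 °C should then give 3,5-dibromo-2-(2,4-dibromophenoxy)-6-methoxyphenyl acetate F4.
  - K2CO3 in MeOH at 0 °C releases 3,5-dibromo-2-(2,4-dibromophenoxy)-6-methoxyphenol F5.
  - The single remaining ring-A position of F5, para to OH, is brominated with one equivalent of Bu4NBr3 (CH2Cl2/MeOH) or Br2 (AcOH) to give 9.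

**Step 3.**

- What may go wrong: the C–B bond may be lost by hydrolysis and protodeboronation on first contact with aqueous base, before hydroperoxide has bound to boron.
- Fallback (oxygen introduced through a C–I bond, without boron), setting out from 2 and 3 and returning at 7:
  - The coupling of step 2 is run in the dark with perfluorohexyl iodide (2.5 equiv) in place of 4. The aryl anion formed via 5 then attacks iodine, as in known nucleophile/aryne/perfluoroalkyl iodide couplings, and should give the stable, chromatographable 2,4-dibromo-1-(2-iodo-3-methoxyphenoxy)benzene F6.
  - iPrMgCl·LiCl (1.05 equiv) in THF at −40 °C exchanges the doubly oxygen-flanked iodide far faster than either bromide and should give [2-(2,4-dibromophenoxy)-6-methoxyphenyl]magnesium chloride F7.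
  - F7 is treated with tert-butyl peroxybenzoate at −40 to 0 °C (perester O-alkoxylation of a Grignard reagent) to give 2-tert-butoxy-1-(2,4-dibromophenoxy)-3-methoxybenzene F8.
  - TFA in CH2Cl2 at 0 °C removes the tert-butyl group to give 7.

## Further compounds

F1 | step 2 | 2-(2,4-dibromophenoxy)-6-methoxybenzaldehyde | COc1cccc(Oc2ccc(Br)cc2Br)c1C=O
F2 | step 2 | 2-(2,4-dibromophenoxy)-6-methoxyphenyl formate | COc1cccc(Oc2ccc(Br)cc2Br)c1OC=O
F3 | step 4 | 2-(2,4-dibromophenoxy)-6-methoxyphenyl acetate | COc1cccc(Oc2ccc(Br)cc2Br)c1OC(C)=O
F4 | step 4 | 3,5-dibromo-2-(2,4-dibromophenoxy)-6-methoxyphenyl acetate | COc1c(Br)cc(Br)c(Oc2ccc(Br)cc2Br)c1OC(C)=O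
F5 | step 4 | 3,5-dibromo-2-(2,4-dibromophenoxy)-6-methoxyphenol | COc1c(Br)cc(Br)c(Oc2ccc(Br)cc2Br)c1O
F6 | step 3 | 2,4-dibromo-1-(2-iodo-3-methoxyphenoxy)benzene | COc1cccc(Oc2ccc(Br)cc2Br)c1I
F7 | step 3 | [2-(2,4-dibromophenoxy)-6-methoxyphenyl]magnesium chloride | COc1cccc(Oc2ccc(Br)cc2Br)c1[Mg]Cl
F8 | step 3 | 2-tert-butoxy-1-(2,4-dibromophenoxy)-3-methoxybenzene | COc1cccc(Oc2ccc(Br)cc2Br)c1OC(C)(C)C
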